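Atom labels used throughout: C1 (allyl-bearing bridgehead), C2 (CH2), C3 (CH–OMe), C4 (CH–OH), C5 (methoxy-bearing bridgehead), C6 (CH–aryl), C7 (CH–CH3), C8 (ketone). Cyclopentane intermediates keep these labels in the discussion; their names use their own locants.

## The problem

Target 18 is a bicyclo[3.2.1]octan-8-one: a cyclopentanone ring (C1, C8, C5, C6, C7) spanned by the three-carbon bridge C2–C3–C4, so that the ketone C8 lies between two quaternary bridgeheads, C1 (allyl) and C5 (methoxy). Six stereocentres have to be set. Four are contiguous on the five-membered ring (C1, C7, C6, C5), with the methyl group endo (toward the three-carbon bridge) and the aryl group exo and trans to it; the other two are the equatorial methoxy group at C3 and the axial hydroxyl at C4. Only one needs an external source of chirality. The C7 methyl centre can place the C6 aryl group trans to itself, the aryl group can send a carbon electrophile to the opposite face of C5, a tether from C5 then fixes C1, C3 can settle thermodynamically next to a carbonyl, and C4 is left to reagent approach on the rigid cage. The terminal allyl group excludes hydrogenation, hydroboration and strong electrophiles, and the trimethoxyphenyl ring does not tolerate strong Lewis acids or oxidants. The C4–OH/C8=O pair is a β-hydroxy ketone with a quaternary α-carbon that can open by retro-aldol under base, and any intermediate with C4 as a ketone is a non-enolisable β-diketone open to retro-Claisen cleavage by nucleophilic bases. The enabling feature is that C2 is a bare methylene between C1, the α-carbon of the C8 ketone, and C3: with C4 at the ketone level, C8 and C4 are the carbonyls of a 1,5-diketone through C1–C2–C3, so C1–C2 is a Michael bond between a cyclopentanone enolate and an acryloyl group on C5. Because C5 is quaternary and the acceptor carbonyl has no α-hydrogen, that cyclopentanone can enolise in one direction only.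

## Retrosynthesis

**C4–H.** The carbinol of 18 is taken back to the ketone of dione 17. Carrying a protected C4 alcohol instead would remove the carbonyl that makes the bridge closable and that lets C3 equilibrate. Dione 17 has one stereocentre fewer. The forward reduction must prefer C4 over C8 and deliver hydride from the side away from the C8 bridge, so that the hydroxyl ends axial.

**C1–C2 (key cut).** The bridge of 17 could be opened at C1–C2, C2–C3 or C4–C5. A C4–C5 cut would mean acylating a bridged ketone at a position that becomes quaternary between two carbonyls, and a C2–C3 cut has no activating group on the right carbon. The C1–C2 cut is a retro-Michael step to monocyclic 16, in which the 2-methoxyacryloyl group sits on C5 and C1 is the only enolisable carbon. It removes a ring, the quaternary C1 centre and the C3 centre in one move. The forward step asks for a 6-endo closure by a tertiary enolate onto a methoxy-substituted acceptor under conditions that spare the β-diketone.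

**C2=C3 (the methylene carbon).** The terminal CH2 of 16 is removed to give methoxyacetyl diketone 13; forward, it arrives by Mannich methylenation. This is preferred to attaching a complete 2-methoxyacryloyl electrophile to C5, since acryloyl halides react with enolates at oxygen, at the acyl carbon and at the β-carbon. The forward step must enolise the side chain and not the ring.

**C4–C5.** The bond between the quaternary C5 and the side-chain carbonyl of 13 is cut at the alcohol oxidation level (12), giving silyl enol ether 10 and methoxyacetaldehyde 11. An aldol addition is chosen over direct acylation because a tetrasubstituted, oxygen-bearing enolate tends to acylate on oxygen, whereas aldehydes react at carbon; the price is the oxidation of 12 to 13. The new C–C bond must form anti to the aryl group on C6, which leaves the methoxy group cis to aryl as the target requires.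

**C6–aryl.** Silyl enol ether 10 is the trapped enolate of a conjugate addition. Cutting C6–aryl gives 2-methoxy enone 7 and aryl bromide 8 (used as Grignard reagent 9). Putting the methoxy group on before the aryl group means the C5 enolate forms at one defined position and the last group to reach C5 is carbon, as the C5 configuration demands. The aryl group must add anti to the γ-methyl group.

**C5–OMe.** The methoxy group of 7 is traced to epoxy ketone 6 and from there to plain enone 5. An α-diketone enol ether was rejected because the diketone would enolise toward the allyl-bearing carbon. Methoxide must open the epoxide at the carbonyl α-carbon, and the adduct must lose water without disturbing the C7 centre.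

**C7–CH3 and C1–allyl.** Enone 5 is the elimination product of silyloxy ketone 4, which is cut at both the C7–methyl and the C1–allyl bonds to enone 1, a methyl cuprate and allyl bromide 2. The silyloxy group of 1 does three jobs. It sends the methyl group to the opposite face, which is the only absolute stereocontrol in the route. It leaves the conjugate-addition enolate on the side where the allyl group is wanted. It then departs as silanol to place the enone on the other side. A ring lacking this group would need a regioselective enolisation next to a β-methyl carbon, which is not reliable. The forward alkylation must outrun enolate equilibration.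

## Roads not taken

**Alternative 1:** The cut is the C5–C8 bond of the cyclopentanone. In the forward direction a triazolium-derived N-heterocyclic carbene turns the aldehyde of keto aldehyde A2 into its acyl anion equivalent, which adds to the acetal-activated ketone and gives the α-hydroxy cyclopentanone A1 with the tertiary C5 carbinol.
- Merits: the C–C bond formation is catalytic and redox-neutral, the C5 oxygen and a masked C4 aldehyde arrive together, and no stoichiometric copper or α-methoxy enone chemistry is needed. In these respects it is better than the chosen plan.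
- Weak points: A1 holds only the five-membered ring. The allyl group, C2, C3 and both the C1–C2 and C3–C4 bonds are still missing, so the bridge must be annulated onto a ketone α-carbon and a neopentyl aldehyde. The tertiary hydroxyl must be methylated next to a ketone, where retro-benzoin and α-ketol shifts threaten under base. A2 carries an acyclic syn methyl/aryl pair whose benzylic centre is α to a ketone and epimerisable under the basic carbene conditions.
- Comparison: the chosen plan sets against the catalytic elegance a ring-based stereochemical relay from one purchased centre, and a key step after which a single reduction remains.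

**Alternative 2:** The cut is the pair C1–C8 and C4–C5, leading back to the cyclobutane-fused cyclohexanone A4, a [2+2] photoadduct. In the forward direction AlCl3 or EtAlCl2 activates the carbonyl of A4; C1 shifts from C5 to C8, leaving a methoxy-stabilised cation at C5, and C4 then shifts from C8 to C5 to give bicyclo[3.2.1]octan-8-one A3.
- Merits: the whole bridged skeleton and both quaternary bridgeheads appear in one strain-driven step, and the photocycloaddition joins two halves convergently. In skeletal bonds per step this is better than the chosen plan, whose key step forms one bond.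
- Weak points: A3 lacks the C3 methoxy group. It would have to be added by desilylation, oxidation at C4, enolate oxygenation at C3, methylation and reduction, which ends at the same C4 reduction problem as the chosen plan after several more steps. The strong Lewis acid meets an allyl group next to the C5 cation, aryl methyl ethers and a silyl ether. The regio- and stereochemistry of a photocycloaddition between a tetrasubstituted α-methoxy enone and a β-methylstyrene is uncertain, and the enone partner needs its own enantioselective synthesis.
- Comparison: the chosen plan has the full oxygenation pattern in place before the key step and closes the ring with a catalytic base.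

**Alternative 3:** The cut is the C1–allyl and C5–C6 bonds, leading back to the aryl allyl ether A6, in which C1–C5 and C8 form a benzene ring. In the forward direction Et2AlCl and heat move the allyl group from oxygen to the substituted ortho carbon C1 by a [3,3] shift. The resulting 2,4-dienone attacks the ionised benzylic carbon C6 through C5, and the C4 oxocarbenium ion loses its methyl group to give ene-dione A5.
- Merits: it is the shortest road by a wide margin, starting from two simple arenes. A5 is the 2,3-didehydro analogue of 17, so one conjugate reduction would join the chosen endgame. In step count it is clearly better.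
- Weak points: the quaternary C1 centre is set in the Claisen step with only the acyclic C7 centre to guide it. Ionisation of the benzylic alcohol before the shift invites elimination to a 1,2-diarylpropene, which destroys C7, and Friedel–Crafts chemistry. The allyl group must migrate to an already substituted ortho carbon while the other ortho carbon also bears a substituent. Absolute configuration rests on a benzylic centre adjacent to a cation.
- Comparison: the chosen plan is longer, but each stereocentre is introduced in a separate, ring-controlled step of a well-known type, and the single enantiomer is secured from 1.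

Key step: step 9

Assumption: (S)-4-(tert-butyldimethylsilyloxy)cyclopent-2-enone 1 and methoxyacetaldehyde 11 are taken as purchasable. The allyl-bearing carbon of 4–16 is drawn trans to methyl, but it is planarised in step 9, so its configuration does not affect the outcome.

## Route

Step 1
Reactants: 1 (4S)-4-[(tert-butyldimethylsilyl)oxy]cyclopent-2-en-1-one; 2 allyl bromide (3-bromoprop-1-ene)
Product: 4 (2S,3S,4S)-4-[(tert-butyldimethylsilyl)oxy]-3-methyl-2-(prop-2-en-1-yl)cyclopentan-1-one, via lithium enolate 3 (not isolated)
Conditions: Me2CuLi (from CuI, MeLi), Et2O/THF, −78 °C; then DMPU, 2 (excess), −78 to −20 °C; aq. NH4Cl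
Reagents that add atoms: lithium dimethylcuprate, [Li+].C[Cu-]C
Why: Tandem cuprate conjugate addition–enolate alkylation (three-component coupling on a 4-silyloxycyclopentenone): methyl adds anti to the silyloxy group, and the regiodefined enolate 3 is allylated anti to the new methyl group, so the all-trans ketone should result.

Step 2
Reactants: 4 (2S,3S,4S)-4-[(tert-butyldimethylsilyl)oxy]-3-methyl-2-(prop-2-en-1-yl)cyclopentan-1-one
Product: 5 (4R,5S)-4-methyl-5-(prop-2-en-1-yl)cyclopent-2-en-1-one
Conditions: DBU, CH2Cl2, 0 °C to rt
Reagents that add atoms: none
Why: E1cB β-elimination: DBU enolises toward the CH2 next to the silyloxy carbon and the silanol leaves, giving the enone on the side away from the methyl group; the methyl centre is untouched and the allyl centre stays in its thermodynamic trans arrangement.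

Step 3
Reactants: 5 (4R,5S)-4-methyl-5-(prop-2-en-1-yl)cyclopent-2-en-1-one
Product: 6 (1R,3S,4S,5R)-4-methyl-3-(prop-2-en-1-yl)-6-oxabicyclo[3.1.0]hexan-2-one (epoxide oxygen anti to methyl)
Conditions: 30% H2O2, NaOH (cat.), MeOH, 0 °C
Reagents that add atoms: hydrogen peroxide, OO
Why: Weitz–Scheffer nucleophilic epoxidation: hydroperoxide adds to the enone β-carbon anti to the neighbouring methyl group and closes to the epoxide, while the isolated terminal alkene is inert to the nucleophilic oxidant; the epoxide configuration is lost in step 4.

Step 4
Reactants: 6 (1R,3S,4S,5R)-4-methyl-3-(prop-2-en-1-yl)-6-oxabicyclo[3.1.0]hexan-2-one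
Product: 7 (4R,5S)-2-methoxy-4-methyl-5-(prop-2-en-1-yl)cyclopent-2-en-1-one
Conditions: NaOMe (0.3 equiv), MeOH, 0 °C to rt
Reagents that add atoms: methanol (as NaOMe/MeOH), CO
Why: Methoxide opens the epoxy ketone by SN2 at the carbonyl α-carbon, and the β-hydroxy-α-methoxy ketone dehydrates by E1cB to the 2-methoxy enone, the classical conversion of α,β-epoxy ketones into α-alkoxy enones; a low temperature and a short reaction time are chosen to keep the γ-methyl centre from exchanging.

Step 5
Reactants: 7 (4R,5S)-2-methoxy-4-methyl-5-(prop-2-en-1-yl)cyclopent-2-en-1-one; 8 5-bromo-1,2,3-trimethoxybenzene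
Product: 10 trimethyl{[(3S,4S,5S)-2-methoxy-4-methyl-5-(prop-2-en-1-yl)-3-(3,4,5-trimethoxyphenyl)cyclopent-1-en-1-yl]oxy}silane, via 3,4,5-trimethoxyphenylmagnesium bromide 9 (not isolated)
Conditions: 8, Mg, THF, rt; then CuBr·SMe2 (10 mol%), Me3SiCl, 7, THF, −78 to −40 °C; Et3N, aq. NaHCO3
Reagents that add atoms: chlorotrimethylsilane, C[Si](C)(C)Cl
Why: Copper-catalysed conjugate addition of the aryl Grignard reagent accelerated by the silyl chloride: the aryl group adds to the β-carbon anti to the adjacent methyl group, and the enolate is caught as the regiodefined tetrasubstituted silyl enol ether.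

Step 6
Reactants: 10 trimethyl{[(3S,4S,5S)-2-methoxy-4-methyl-5-(prop-2-en-1-yl)-3-(3,4,5-trimethoxyphenyl)cyclopent-1-en-1-yl]oxy}silane; 11 methoxyacetaldehyde
Product: 12 (2S,3R,4S,5S)-5-(1-hydroxy-2-methoxyethyl)-5-methoxy-3-methyl-2-(prop-2-en-1-yl)-4-(3,4,5-trimethoxyphenyl)cyclopentan-1-one (both carbinol epimers)
Conditions: BF3·OEt2, CH2Cl2, −78 °C; aq. NaHCO3
Reagents that add atoms: none
Why: Mukaiyama aldol addition: the activated aldehyde is attacked by the methoxy-bearing enol carbon from the face anti to the adjacent aryl group (the allyl group shields the same lower face), which sets the quaternary C5 with the carbon chain trans to aryl; loss of the silyl group makes the addition irreversible and avoids retro-aldol of a hindered metal aldolate, and the carbinol configuration is irrelevant.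

Step 7
Reactants: 12 (2S,3R,4S,5S)-5-(1-hydroxy-2-methoxyethyl)-5-methoxy-3-methyl-2-(prop-2-en-1-yl)-4-(3,4,5-trimethoxyphenyl)cyclopentan-1-one
Product: 13 (2S,3R,4S,5R)-5-methoxy-5-(methoxyacetyl)-3-methyl-2-(prop-2-en-1-yl)-4-(3,4,5-trimethoxyphenyl)cyclopentan-1-one
Conditions: Dess–Martin periodinane, CH2Cl2, rt
Reagents that add atoms: none
Why: Dess–Martin oxidation of the secondary alcohol under non-basic conditions, which avoids retro-aldol of 12 and retro-Claisen of the non-enolisable β-diketone formed; the alkene and the arene are not affected.

Step 8
Reactants: 13 (2S,3R,4S,5R)-5-methoxy-5-(methoxyacetyl)-3-methyl-2-(prop-2-en-1-yl)-4-(3,4,5-trimethoxyphenyl)cyclopentan-1-one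
Product: 16 (2S,3R,4S,5R)-5-methoxy-5-(2-methoxyprop-2-enoyl)-3-methyl-2-(prop-2-en-1-yl)-4-(3,4,5-trimethoxyphenyl)cyclopentan-1-one, via Mannich base 14 (not isolated), via trimethylammonium iodide 15 (not isolated)
Conditions: LiN(SiMe3)2, THF, −78 °C; CH2=NMe2+ I−, −78 to 0 °C; MeI, rt; aq. NaHCO3, CH2Cl2
Reagents that add atoms: Eschenmoser's salt (N,N-dimethylmethyleneiminium iodide), C=[N+](C)C.[I-]
Why: Mannich methylenation: the bulky amide base removes a proton from the unhindered CH2(OMe) of the side chain in preference to the tertiary, doubly flanked ring C–H, the enolate is aminomethylated, and N-methylation followed by E1cB loss of trimethylamine gives the 2-methoxy enone; bicarbonate is too weak to enolise the ring ketone, so the acceptor can be isolated before the ring closure.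

Step 9
Reactants: 16 (2S,3R,4S,5R)-5-methoxy-5-(2-methoxyprop-2-enoyl)-3-methyl-2-(prop-2-en-1-yl)-4-(3,4,5-trimethoxyphenyl)cyclopentan-1-one
Product: 17 (1R,3S,5R,6S,7R)-3,5-dimethoxy-7-methyl-1-(prop-2-en-1-yl)-6-(3,4,5-trimethoxyphenyl)bicyclo[3.2.1]octane-4,8-dione (target numbering)
Conditions: Cs2CO3 (0.2 equiv), dry MeCN (0.02 M), rt
Reagents that add atoms: none
Why: Carbonate reversibly removes the C1 proton, the only acidic C–H (C5 is quaternary and the acceptor carbonyl has no α-hydrogen); the enolate carbon adds to the unsubstituted terminus C2 of the 2-methoxyacryloyl group and the resulting methoxy enolate is protonated at C3. The closest known reaction type is the Michael closure of 2-acryloylcycloalkanones, the second stage of the α,α′-annulation of cycloalkanone enolates or enamines with acryloyl chloride that gives bicyclo[3.2.1]octane-2,8-diones and bicyclo[3.3.1]nonane-2,9-diones. The six-membered ring C1–C2–C3–C4–C5–C8 closes in the 6-endo-trig mode at the acceptor, with the enolate double bond also inside the new ring. The C1 configuration is dictated by the tether: the acyl group on C5 can reach only the enolate face syn to it, so C2 arrives cis to C4 across C8 and the allyl group is pushed exo, whatever the C1 configuration of 16 was. C3 is set by protonation, which is reversible next to the C4 ketone and should settle with the methoxy group equatorial, because the axial position points at the endo methyl group on C7. The step needs C- over O-attack of the enolate and ring closure over retro-Claisen cleavage; O-attack is reversible and the C–C adduct is the thermodynamic sink, and a catalytic, poorly nucleophilic base in a dry aprotic solvent protects the β-diketone. The methoxy group lowers the electrophilicity of the acceptor, which intramolecularity and the fixed cis placement of donor and acceptor on the five-membered ring should offset.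

Step 10
Reactants: 17 (1R,3S,5R,6S,7R)-3,5-dimethoxy-7-methyl-1-(prop-2-en-1-yl)-6-(3,4,5-trimethoxyphenyl)bicyclo[3.2.1]octane-4,8-dione
Product: 18 (1R,3S,4S,5S,6S,7R)-4-hydroxy-3,5-dimethoxy-7-methyl-1-(prop-2-en-1-yl)-6-(3,4,5-trimethoxyphenyl)bicyclo[3.2.1]octan-8-one
Conditions: LiBH(s-Bu)3 (1.1 equiv), THF, −78 °C; AcOH, −78 °C
Reagents that add atoms: none
Why: Ketone reduction with a bulky trialkylborohydride: C8 lies between two quaternary bridgeheads and should react more slowly than C4, and the hydride should enter C4 equatorially, anti to the C5–C8 bond and away from the C8 bridge and the axial C2–H (as in such reductions of cyclohexanones with one sp2 carbon at a 3-position), giving the axial alcohol; the cold acidic quench prevents retro-aldol opening of the alkoxide.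

## Compound list

1 | (4S)-4-[(tert-butyldimethylsilyl)oxy]cyclopent-2-en-1-one | O=C1C=C[C@@H](O[Si](C)(C)C(C)(C)C)C1 | starting material
2 | allyl bromide (3-bromoprop-1-ene) | C=CCBr | starting material
3 | lithium (3S,4S)-4-[(tert-butyldimethylsilyl)oxy]-3-methylcyclopent-1-en-1-olate | [Li+].[O-]C1=C[C@H](C)[C@@H](O[Si](C)(C)C(C)(C)C)C1 | intermediate
4 | (2S,3S,4S)-4-[(tert-butyldimethylsilyl)oxy]-3-methyl-2-(prop-2-en-1-yl)cyclopentan-1-one | C=CC[C@@H]1C(=O)C[C@H](O[Si](C)(C)C(C)(C)C)[C@H]1C | intermediate
5 | (4R,5S)-4-methyl-5-(prop-2-en-1-yl)cyclopent-2-en-1-one | C=CC[C@@H]1C(=O)C=C[C@H]1C | intermediate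
6 | (1R,3S,4S,5R)-4-methyl-3-(prop-2-en-1-yl)-6-oxabicyclo[3.1.0]hexan-2-one | C=CC[C@@H]1C(=O)[C@@H]2O[C@@H]2[C@H]1C | intermediate
7 | (4R,5S)-2-methoxy-4-methyl-5-(prop-2-en-1-yl)cyclopent-2-en-1-one | C=CC[C@@H]1C(=O)C(OC)=C[C@H]1C | intermediate
8 | 5-bromo-1,2,3-trimethoxybenzene | COc1cc(Br)cc(OC)c1OC | starting material
9 | 3,4,5-trimethoxyphenylmagnesium bromide | COc1cc([Mg]Br)cc(OC)c1OC | intermediate
10 | trimethyl{[(3S,4S,5S)-2-methoxy-4-methyl-5-(prop-2-en-1-yl)-3-(3,4,5-trimethoxyphenyl)cyclopent-1-en-1-yl]oxy}silane | C=CC[C@@H]1C(O[Si](C)(C)C)=C(OC)[C@H](c2cc(OC)c(OC)c(OC)c2)[C@H]1C | intermediate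
11 | methoxyacetaldehyde | COCC=O | starting material
12 | (2S,3R,4S,5S)-5-(1-hydroxy-2-methoxyethyl)-5-methoxy-3-methyl-2-(prop-2-en-1-yl)-4-(3,4,5-trimethoxyphenyl)cyclopentan-1-one (carbinol epimers) | C=CC[C@@H]1C(=O)[C@@](OC)(C(O)COC)[C@H](c2cc(OC)c(OC)c(OC)c2)[C@H]1C | intermediate
13 | (2S,3R,4S,5R)-5-methoxy-5-(methoxyacetyl)-3-methyl-2-(prop-2-en-1-yl)-4-(3,4,5-trimethoxyphenyl)cyclopentan-1-one | C=CC[C@@H]1C(=O)[C@@](OC)(C(=O)COC)[C@H](c2cc(OC)c(OC)c(OC)c2)[C@H]1C | intermediate
14 | (2S,3R,4S,5R)-5-[3-(dimethylamino)-2-methoxypropanoyl]-5-methoxy-3-methyl-2-(prop-2-en-1-yl)-4-(3,4,5-trimethoxyphenyl)cyclopentan-1-one (side-chain epimers) | C=CC[C@@H]1C(=O)[C@@](OC)(C(=O)C(OC)CN(C)C)[C@H](c2cc(OC)c(OC)c(OC)c2)[C@H]1C | intermediate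
15 | 2-methoxy-N,N,N-trimethyl-3-[(1R,2S,3R,4S)-1-methoxy-3-methyl-5-oxo-4-(prop-2-en-1-yl)-2-(3,4,5-trimethoxyphenyl)cyclopentyl]-3-oxopropan-1-aminium iodide (methiodide of 14) | C=CC[C@@H]1C(=O)[C@@](OC)(C(=O)C(OC)C[N+](C)(C)C)[C@H](c2cc(OC)c(OC)c(OC)c2)[C@H]1C.[I-] | intermediate
16 | (2S,3R,4S,5R)-5-methoxy-5-(2-methoxyprop-2-enoyl)-3-methyl-2-(prop-2-en-1-yl)-4-(3,4,5-trimethoxyphenyl)cyclopentan-1-one | C=CC[C@@H]1C(=O)[C@@](OC)(C(=O)C(OC)=C)[C@H](c2cc(OC)c(OC)c(OC)c2)[C@H]1C | intermediate
17 | (1R,3S,5R,6S,7R)-3,5-dimethoxy-7-methyl-1-(prop-2-en-1-yl)-6-(3,4,5-trimethoxyphenyl)bicyclo[3.2.1]octane-4,8-dione (target numbering) | C=CC[C@]12C[C@H](OC)C(=O)[C@](OC)(C1=O)[C@H](c1cc(OC)c(OC)c(OC)c1)[C@H]2C | intermediate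
18 | (1R,3S,4S,5S,6S,7R)-4-hydroxy-3,5-dimethoxy-7-methyl-1-(prop-2-en-1-yl)-6-(3,4,5-trimethoxyphenyl)bicyclo[3.2.1]octan-8-one | C=CC[C@]12C[C@H](OC)[C@H](O)[C@](OC)(C1=O)[C@H](c1cc(OC)c(OC)c(OC)c1)[C@H]2C | target

## Step count and least certain steps

Total steps: 10. Longest linear sequence: 10 steps (1 to 18); the aryl Grignard reagent 9 is made in the flask within step 5.

**Step 9 (key step).** The most likely failures are retro-Claisen cleavage of the non-enolisable β-diketone by adventitious hydroxide, and slow closure. The enolate carbon is tertiary and the acceptor is deactivated by its methoxy group, so intermolecular Michael addition could compete. Fallback: setting out from 16, soft enolisation with Me3SiOTf and Et3N, possible only toward C1, would give the trimethylsilyl enol ether of the ring ketone F7. A chelating Lewis acid such as TiCl4 or Me2AlCl, held between the side-chain carbonyl and its methoxy group, would then bring about an intramolecular Mukaiyama–Michael addition. Aqueous work-up, with brief DBU equilibration of C3 if needed, comes back to the route at 17.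

**Step 10.** What may go wrong is poor facial selectivity (hydride entering from the C8 side to give the equatorial alcohol), competing reduction at C8, or retro-aldol opening of the lithium alkoxide on warming. The cage has only one axial hydrogen and an sp2 carbon opposing axial attack, so the preference for equatorial attack is not assured. Fallback: from 17, a small hydride under conditions that favour axial attack (NaBH4, CeCl3, MeOH, −78 °C) would be used on purpose to make the equatorial C4-epimeric alcohol F8. Mitsunobu inversion with 4-nitrobenzoic acid, PPh3 and DIAD would give the axial 4-nitrobenzoate F9, and mild methanolysis (K2CO3, MeOH, 0 °C) would come back to the route at 18.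

**Step 4.** Under methoxide the methyl-bearing γ-carbon may lose its configuration through dienolate formation, or the double bond may migrate to the more substituted position. Fallback: from 4, kinetic enolisation toward the CH2 group (LiN(SiMe3)2, THF, −78 °C) and hydroxylation with 2-(phenylsulfonyl)-3-phenyloxaziridine would give the 5-hydroxy ketone F3. O-Methylation with MeOTf and 2,6-di-tert-butyl-4-methylpyridine would give the 5-methoxy ketone F4. DBU would then expel the silanol and come back to the route at 7 without ever exposing an enone to alkoxide.

**Step 8.** Enolisation may occur at the ring C–H, or the two enolates may exchange a proton, which would lead to aminomethylation at C1. Fallback: from 10, with the methylene carbon installed before the C4–C5 bond. Methylenation of 11 (aqueous CH2O, Me2NH·HCl) would give 2-methoxyprop-2-enal F5. Mukaiyama aldol addition of 10 to F5 (BF3·OEt2, −78 °C) would give the allylic alcohol F6, and Dess–Martin oxidation would come back to the route at 16.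

**Step 1.** The enolate may equilibrate before it is alkylated (proton transfer to the other α-carbon, loss of silanolate and a second cuprate addition), and over-alkylation is possible. Fallback: from 1, Me2CuLi addition with a proton quench would give the trans silyloxy ketone F1. DBU would give (S)-4-methylcyclopent-2-en-1-one F2. Deprotonation at the only enolisable carbon with LiN(i-Pr)2 (THF, −78 °C) and alkylation with 2, anti to the methyl group, would come back to the route at 5.

## Further compounds

F1 | step 1 | (3S,4S)-3-[(tert-butyldimethylsilyl)oxy]-4-methylcyclopentan-1-one | C[C@@H]1[C@@H](O[Si](C)(C)C(C)(C)C)CC(=O)C1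
F2 | step 1 | (S)-4-methylcyclopent-2-en-1-one | C[C@@H]1C=CC(=O)C1
F3 | step 4 | 4-[(tert-butyldimethylsilyl)oxy]-5-hydroxy-3-methyl-2-(prop-2-en-1-yl)cyclopentan-1-one (ring configured as 4, hydroxyl trans to silyloxy) | C=CC[C@@H]1C(=O)[C@@H](O)[C@H](O[Si](C)(C)C(C)(C)C)[C@H]1C
F4 | step 4 | 4-[(tert-butyldimethylsilyl)oxy]-5-methoxy-3-methyl-2-(prop-2-en-1-yl)cyclopentan-1-one (ring configured as 4, methoxy trans to silyloxy) | C=CC[C@@H]1C(=O)[C@@H](OC)[C@H](O[Si](C)(C)C(C)(C)C)[C@H]1C
F5 | step 8 | 2-methoxyprop-2-enal | C=C(OC)C=O
F6 | step 8 | (2S,3R,4S,5S)-5-(1-hydroxy-2-methoxyprop-2-en-1-yl)-5-methoxy-3-methyl-2-(prop-2-en-1-yl)-4-(3,4,5-trimethoxyphenyl)cyclopentan-1-one (carbinol epimers) | C=CC[C@@H]1C(=O)[C@@](OC)(C(O)C(OC)=C)[C@H](c2cc(OC)c(OC)c(OC)c2)[C@H]1C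
F7 | step 9 | trimethylsilyl enol ether of the ring ketone of 16 (enol double bond between the allyl-bearing carbon and the former carbonyl carbon; other centres as in 16) | C=CCC1=C(O[Si](C)(C)C)[C@@](OC)(C(=O)C(OC)=C)[C@H](c2cc(OC)c(OC)c(OC)c2)[C@H]1C
F8 | step 10 | (1R,3S,4R,5S,6S,7R)-4-hydroxy-3,5-dimethoxy-7-methyl-1-(prop-2-en-1-yl)-6-(3,4,5-trimethoxyphenyl)bicyclo[3.2.1]octan-8-one (equatorial C4 epimer of 18) | C=CC[C@]12C[C@H](OC)[C@@H](O)[C@](OC)(C1=O)[C@H](c1cc(OC)c(OC)c(OC)c1)[C@H]2C
F9 | step 10 | 4-nitrobenzoate of 18 (axial ester at C4) | C=CC[C@]12C[C@H](OC)[C@H](OC(=O)c3ccc(cc3)[N+](=O)[O-])[C@](OC)(C1=O)[C@H](c1cc(OC)c(OC)c(OC)c1)[C@H]2C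
A1 | alternative 1 | 2-(dimethoxymethyl)-2-hydroxy-4-methyl-3-(3,4,5-trimethoxyphenyl)cyclopentan-1-one | O=C1C[C@H](C)[C@@H](c2cc(OC)c(OC)c(OC)c2)[C@]1(O)C(OC)OC
A2 | alternative 1 | 6,6-dimethoxy-3-methyl-5-oxo-4-(3,4,5-trimethoxyphenyl)hexanal | O=CC[C@H](C)[C@@H](c1cc(OC)c(OC)c(OC)c1)C(=O)C(OC)OC
A3 | alternative 2 | 4-[(tert-butyldimethylsilyl)oxy]-5-methoxy-7-methyl-1-(prop-2-en-1-yl)-6-(3,4,5-trimethoxyphenyl)bicyclo[3.2.1]octan-8-one (target numbering, no C3 methoxy group) | C=CC[C@]12CC[C@H](O[Si](C)(C)C(C)(C)C)[C@](OC)(C1=O)[C@H](c1cc(OC)c(OC)c(OC)c1)[C@H]2C
A4 | alternative 2 | cis-fused 3-[(tert-butyldimethylsilyl)oxy]-1-methoxy-7-methyl-6-(prop-2-en-1-yl)-8-(3,4,5-trimethoxyphenyl)bicyclo[4.2.0]octan-2-one | C=CC[C@]12CC[C@H](O[Si](C)(C)C(C)(C)C)C(=O)[C@@]1(OC)[C@H](c1cc(OC)c(OC)c(OC)c1)[C@H]2C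
A5 | alternative 3 | 3,5-dimethoxy-7-methyl-1-(prop-2-en-1-yl)-6-(3,4,5-trimethoxyphenyl)bicyclo[3.2.1]oct-2-ene-4,8-dione (target numbering) | C=CC[C@]12C=C(OC)C(=O)[C@](OC)(C1=O)[C@H](c1cc(OC)c(OC)c(OC)c1)[C@H]2C
A6 | alternative 3 | 2-[3,4,5-trimethoxy-2-(prop-2-en-1-yloxy)phenyl]-1-(3,4,5-trimethoxyphenyl)propan-1-ol (either carbinol epimer) | C=CCOc1c(OC)c(OC)c(OC)cc1[C@H](C)C(O)c1cc(OC)c(OC)c(OC)c1
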